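The earlier runs and the new flask were generated by integration on assumed constants, noise included.

- An easy step first: divide what a run has made of J by what it has lost of D. That share of reacted D found as J is the selectivity s.

| flask | D | temperature | remark | time |
|---|---|---|---|---|
| beta | 1.1 M | 40 °C | run made earlier |  |
| theta | 2.4 M | 73 °C | run made earlier |  |
| cedar | 1.6 M | 25 °C |  | 3.0 h |
| elm | 1.6 M | 85 °C |  | 3.0 h |
| birch | 1.6 M | 55 °C |  | 3.0 h |

| run | time / min | J / % | D / % |
|---|---|---|---|
| beta | 15.0 | 13.3 | 81.7 |
| beta | 30.0 | 24.3 | 67.2 |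
| beta | 40.0 | 30.0 | 59.0 |
| beta | 60.0 | 40.5 | 44.5 |
| beta | 80.0 | 47.7 | 36.0 |
| beta | 120 | 58.3 | 22.0 |
| theta | 3.00 | 41.5 | 29.0 |
| theta | 6.00 | 50.9 | 8.1 |
| theta | 8.00 | 52.9 | 3.7 |
| theta | 12.0 | 53.4 | 1.3 |
| theta | 15.0 | 53.5 | 0.8 |
| theta | 20.0 | 53.2 | 0.1 |

(readings scatter by 0.5 percentage points)

- percentages count the D that a species holds: one G or X or L counts as two
- percentages count the D that a species holds: one Z counts as three
- J is meant together with its Q
- solid, in amounts per volume of the solution: Q
- reactions considered so far: D -> J; 2 D -> G; D + G -> Z; G -> X; Q <-> J; D + J -> L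

- the best flask by amount of J, in percent of the D charged; "all alike" if 1.5 percentage points covers them all (cedar / elm / birch / all alike)
- amount of J at the end, in percent of the D charged, cedar
- amount of J at the end, in percent of the D charged, elm
- amount of J at the end, in percent of the D charged, birch

- By its last reading, beta has s = 0.747 and theta has s = 0.533.
- D → J needs one D, but the steps that make G and L each need D to meet a second partner, D for G and J for L, so the ratio of side loss to J made, (1 − s)/s, should grow with concentration. Let c be the mean of the starting and last D concentrations. Dividing by c gives 0.504 M⁻¹ for beta and 0.731 M⁻¹ for the hotter theta. Their mean, 0.617 M⁻¹, is the loss ratio a: side loss per J made, per M of D, over a whole run. So s = 1/(1 + a c).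
- First instants: D stands at 1.6 M. Readings give first-order losses of 0.0126 min⁻¹ in beta and 0.413 min⁻¹ in theta. Stretched exponentially with temperature, my reckoning gives 0.00259 min⁻¹ for cedar and 0.0616 min⁻¹ for birch.
- Middle: theta's s is 0.585 up to its first reading and 0.405 afterwards. Loss continues as J builds, so a is a whole-run figure, not an early one.
- End: birch's D lifetime, 16.2 min, is far shorter than 3.0 h, so c is the mean of 1.6 M and nothing. Theta's J reads 53.4% and later 53.2%, with D at 0.1%, so J holds once D has reacted.
- My reckoning: birch, between the runs, takes a and gives 66.9%. Elm, hotter than theta, takes theta's ratio and gives 63.1%. Cedar, colder than beta, keeps 62.8% of its D and gives 22.5%. Birch leads elm by 3.8 percentage points, beyond the margin of 1.5 points.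
- The forecast names birch, with 25% (19% to 31%) for cedar, 60% (51% to 67%) for elm and 66% (59% to 73%) for birch, on "a dimer loss of relative size about 0.45 per M of D", a ratio that differs from a.
- The flasks give 23.3% for cedar, 64.0% for elm and 68.7% for birch, so birch is best.

    D → J (k = 0.103 h⁻¹, Ea = 92.0 kJ mol⁻¹)
    2 D → G (k = 0.0271 M⁻¹ h⁻¹, Ea = 66.0 kJ mol⁻¹)
    D + G → Z (k = 0.00898 M⁻¹ h⁻¹, Ea = 93.0 kJ mol⁻¹)
    G → X (k = 0.142 h⁻¹, Ea = 105 kJ mol⁻¹)
    Q ⇌ J, rate k5*(cs5 - [J]) while solid is left; crystals form when [J] > cs5 (solubility = 27.0 mM, k = 3.60 h⁻¹)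
    D + J → L (k = 0.0493 M⁻¹ h⁻¹, Ea = 88.0 kJ mol⁻¹)
    (constants at 25 °C)

- At 3.00 h, birch holds more L than X: 19.0% against 11.9%. Its J corresponds to a = 0.570 M⁻¹, beside the 0.617 M⁻¹ carried in. That 0.617 M⁻¹ applied to a neighbour of birch charged with 0.96 M, at the same temperature and time, gives 77.2%, and that neighbour holds 78.0%.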